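**Retrosynthetic overview**
1. Feature: in the maleimide ring, N1 lies between the carbonyl carbons C2 and C5. C3=C4 carries the 6-bromoindol-3-yl and 1-methylimidazol-5-yl groups. Removing the heteroatom and joining C2 to C5 leaves a 3,4-diheteroarylcyclobut-3-ene-1,2-dione that already holds the alkene and both substituents.
2. 14 ⇒ N-tosyl imide 13 ⇒ anhydride 12 (NH for O) ⇒ dione 11, by Baeyer–Villiger insertion of O into the C(=O)–C(=O) bond (four- to five-membered ring).
3. 11 ⇒ diisopropyl squarate 4 + indol-3-yl Grignard 5 + imidazol-5-yl Grignard 9. Two 1,2-additions go to the two neighbouring carbonyls, with the first adduct held as silyl ether 7, and one acid-induced double transposition follows.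
4. Ring order: indole, imidazole and the four-membered ring are bought. The five-membered ring is the only ring made (step 6, by expansion), and step 7 converts it from furandione to pyrroledione.

Key step: step 6

Remark: the carbinol stereocentres of 6, 7 and 10 form without control (racemic; 10 as a mixture of diastereomers) and all vanish in step 5. The target has no stereocentre, so no SMILES carries a stereo descriptor.

Step 1
Reactants: 1 6-bromoindole
Product: 2 6-bromo-3-iodo-1H-indole
Conditions: I2, KOH, DMF, rt
Reagents that add atoms: iodine, II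
Why: Electrophilic aromatic iodination of the indole (as its potassium salt) goes to C3, the most nucleophilic carbon, and leaves the C6–Br bond alone.

Step 2
Reactants: 2 6-bromo-3-iodo-1H-indole
Product: 3 6-bromo-3-iodo-1-tosylindole
Conditions: TsCl, 50% aq NaOH, Bu4NHSO4 (cat.), CH2Cl2, 0 °C to rt
Reagents that add atoms: 4-toluenesulfonyl chloride, Cc1ccc(cc1)S(=O)(=O)Cl
Why: Phase-transfer N-sulfonylation of the indole anion is standard, stabilises the labile 3-iodoindole and installs the electron-withdrawing group that later shields the indole C2=C3 bond from the peracid.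

Step 3
Reactants: 3 6-bromo-3-iodo-1-tosylindole; 4 diisopropyl squarate
Product: 6 4-(6-bromo-1-tosylindol-3-yl)-4-hydroxy-2,3-diisopropoxycyclobut-2-en-1-one (racemic), via indol-3-ylmagnesium chloride 5 (not isolated)
Conditions: iPrMgCl·LiCl (1.05 equiv), THF, −40 °C; then transferred into 4 (1.2 equiv), THF, −78 to −30 °C; aq NH4Cl
Reagents that add atoms: none
Why: Iodine–magnesium exchange is far faster at C3–I than at the unactivated C6–Br bond and the 3-magnesiated N-sulfonylindole holds its position, after which the Grignard reagent adds 1,2 to one squarate carbonyl (inverse addition limits a second addition), the new carbinol centre being racemic and erased in step 5.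

Step 4
Reactants: 6 4-(6-bromo-1-tosylindol-3-yl)-4-hydroxy-2,3-diisopropoxycyclobut-2-en-1-one
Product: 7 4-(6-bromo-1-tosylindol-3-yl)-2,3-diisopropoxy-4-(trimethylsilyloxy)cyclobut-2-en-1-one (racemic)
Conditions: N-(trimethylsilyl)imidazole, CH2Cl2, rt
Reagents that add atoms: N-(trimethylsilyl)imidazole, C[Si](C)(C)n1ccnc1
Why: Neutral O-silylation caps the tertiary carbinol without setting off its acid-induced rearrangement, which matters because the rearranged 3-aryl-4-isopropoxycyclobutenedione would take the second nucleophile at the carbonyl next to C–OiPr (the one that is not a vinylogous ester) and place the two heteroaryl groups 1,3 across the ring, whereas 7 offers only the carbonyl adjacent to the indolyl-bearing carbon.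

Step 5
Reactants: 7 4-(6-bromo-1-tosylindol-3-yl)-2,3-diisopropoxy-4-(trimethylsilyloxy)cyclobut-2-en-1-one; 8 5-bromo-1-methylimidazole
Product: 11 3-(6-bromo-1-tosylindol-3-yl)-4-(1-methylimidazol-5-yl)cyclobut-3-ene-1,2-dione, via imidazol-5-ylmagnesium chloride 9 (not isolated), via O-silylated bis-adduct 10 (not isolated)
Conditions: 8 (1.6 equiv), iPrMgCl·LiCl (1.5 equiv), THF, 0 °C to rt; 7, THF, −40 to 0 °C; then 2 M aq HCl, rt to 45 °C
Reagents that add atoms: water, O
Why: Bromine–magnesium exchange gives the C5 Grignard reagent, which adds 1,2 to the strained cyclobutenone carbonyl so that the two heteroaryl groups sit on adjacent ring carbons (a competing conjugate addition–elimination at the β-isopropoxy carbon would converge on the same dione), and aqueous acid then ionises each carbinol position in turn with the push of an isopropoxy group and hydrolyses the oxocarbenium ions, the known sequential-addition and double allylic transposition route from squarates to 3,4-disubstituted cyclobutenediones, run warm because the protonated imidazole slows ionisation.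

Step 6
Reactants: 11 3-(6-bromo-1-tosylindol-3-yl)-4-(1-methylimidazol-5-yl)cyclobut-3-ene-1,2-dione
Product: 12 3-(6-bromo-1-tosylindol-3-yl)-4-(1-methylimidazol-5-yl)furan-2,5-dione
Conditions: CF3CO2H (2 equiv), mCPBA (1.3 equiv), CH2Cl2, 0 °C to rt
Reagents that add atoms: 3-chloroperbenzoic acid, O=C(OO)c1cccc(Cl)c1
Why: The peracid adds to one of the two strained ring carbonyls to give a Criegee adduct, in which the neighbouring acyl carbon shifts from carbon to the proximal peroxide oxygen as 3-chlorobenzoate leaves, so that one oxygen becomes bonded to both former carbonyl carbons (two new C–O bonds, the C(=O)–C(=O) bond broken). This is the Baeyer–Villiger oxidation of a 1,2-diketone, a reaction type known to turn aryl- and diarylcyclobutenediones and benzocyclobutenedione into the corresponding maleic and phthalic anhydrides. The furan-2,5-dione ring is closed by ring expansion from four to five members through the 1,2-acyl shift, not by a cyclisation, relief of four-ring strain drives it, and no stereocentre is formed. Attack at either carbonyl leads to the same anhydride, so no regiochemical question arises. The step needs chemoselectivity against the indole C2=C3 bond, the imidazole and the central alkene: the tosyl group and the dione keep the indole and the alkene electron-poor, and CF3CO2H holds N3 of the imidazole protonated, which shields that ring from the electrophilic oxidant and makes the dione more electrophilic. Acidic peracid is chosen over alkaline peroxide because hydroxide cleaves diarylcyclobutenediones at the acyl–vinyl bond and would also strip the sulfonamide.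

Step 7
Reactants: 12 3-(6-bromo-1-tosylindol-3-yl)-4-(1-methylimidazol-5-yl)furan-2,5-dione
Product: 13 3-(6-bromo-1-tosylindol-3-yl)-4-(1-methylimidazol-5-yl)pyrrole-2,5-dione
Conditions: (Me3Si)2NH, MeOH, DMF, rt
Reagents that add atoms: hexamethyldisilazane, C[Si](C)(C)N[Si](C)(C)C
Why: Hexamethyldisilazane and methanol release ammonia slowly in the flask, which opens the anhydride to the maleamic acid, and silylation of the acid drives the cyclodehydration at room temperature (anhydride-to-imide exchange), conditions too mild to touch the sulfonamide, the aryl bromide or the imidazole.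

Step 8
Reactants: 13 3-(6-bromo-1-tosylindol-3-yl)-4-(1-methylimidazol-5-yl)pyrrole-2,5-dione
Product: 14 didemnimide D, 3-(6-bromo-1H-indol-3-yl)-4-(1-methylimidazol-5-yl)pyrrole-2,5-dione
Conditions: NaOH (4 equiv), THF–H2O, rt to 50 °C; then 1 M HCl to pH 7
Reagents that add atoms: none
Why: Hydroxide attacks the sulfonyl sulfur and expels the indolide, a good leaving group because C3 carries the electron-poor maleimide (hydrolytic N-desulfonylation), while the imide is protected from ring opening as its N-anion and is released on neutralisation, and water rather than methanol is the co-solvent so that no methyl sulfonate can alkylate the imidazole or the imide.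

**Compound list**
1 | 6-bromoindole | Brc1ccc2cc[nH]c2c1 | starting material
2 | 6-bromo-3-iodo-1H-indole | Brc1ccc2c(I)c[nH]c2c1 | intermediate
3 | 6-bromo-3-iodo-1-tosylindole | Cc1ccc(cc1)S(=O)(=O)n1cc(I)c2ccc(Br)cc21 | intermediate
4 | diisopropyl squarate | CC(C)OC1=C(OC(C)C)C(=O)C1=O | starting material
5 | (6-bromo-1-tosylindol-3-yl)magnesium chloride (not isolated) | Cc1ccc(cc1)S(=O)(=O)n1cc([Mg]Cl)c2ccc(Br)cc21 | intermediate
6 | 4-(6-bromo-1-tosylindol-3-yl)-4-hydroxy-2,3-diisopropoxycyclobut-2-en-1-one (racemic) | CC(C)OC1=C(OC(C)C)C(O)(c2cn(S(=O)(=O)c3ccc(C)cc3)c3cc(Br)ccc23)C1=O | intermediate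
7 | 4-(6-bromo-1-tosylindol-3-yl)-2,3-diisopropoxy-4-(trimethylsilyloxy)cyclobut-2-en-1-one (racemic) | CC(C)OC1=C(OC(C)C)C(O[Si](C)(C)C)(c2cn(S(=O)(=O)c3ccc(C)cc3)c3cc(Br)ccc23)C1=O | intermediate
8 | 5-bromo-1-methylimidazole | Cn1cncc1Br | starting material
9 | (1-methylimidazol-5-yl)magnesium chloride (not isolated) | Cn1cncc1[Mg]Cl | intermediate
10 | 4-(6-bromo-1-tosylindol-3-yl)-2,3-diisopropoxy-1-(1-methylimidazol-5-yl)-4-(trimethylsilyloxy)cyclobut-2-en-1-ol (not isolated; diastereomer mixture; chloromagnesium alkoxide until the acid is added) | CC(C)OC1=C(OC(C)C)C(O[Si](C)(C)C)(c2cn(S(=O)(=O)c3ccc(C)cc3)c3cc(Br)ccc23)C1(O)c1cncn1C | intermediate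
11 | 3-(6-bromo-1-tosylindol-3-yl)-4-(1-methylimidazol-5-yl)cyclobut-3-ene-1,2-dione | Cn1cncc1C1=C(c2cn(S(=O)(=O)c3ccc(C)cc3)c3cc(Br)ccc23)C(=O)C1=O | intermediate
12 | 3-(6-bromo-1-tosylindol-3-yl)-4-(1-methylimidazol-5-yl)furan-2,5-dione | Cn1cncc1C1=C(c2cn(S(=O)(=O)c3ccc(C)cc3)c3cc(Br)ccc23)C(=O)OC1=O | intermediate
13 | 3-(6-bromo-1-tosylindol-3-yl)-4-(1-methylimidazol-5-yl)pyrrole-2,5-dione | Cn1cncc1C1=C(c2cn(S(=O)(=O)c3ccc(C)cc3)c3cc(Br)ccc23)C(=O)NC1=O | intermediate
14 | didemnimide D | Cn1cncc1C1=C(c2c[nH]c3cc(Br)ccc23)C(=O)NC1=O | target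

Total step count: 8. Longest linear sequence: 8 steps (1 → 2 → 3 → 6 → 7 → 11 → 12 → 13 → 14).

**Steps most likely to fail**

Step 6. Addition of the peracid to the donor-stabilised carbonyls may be slow, so that oxidative degradation of the indole or imidazole ring takes over. The fallback gives up the ring expansion and closes the maleimide by a base-mediated glyoxylate–acetamide (Perkin-type) condensation. It sets out from 1 and comes back at 14.
- Acylation of 1 at C3 with oxalyl chloride (Et2O, 0 °C) should give 2-(6-bromo-1H-indol-3-yl)-2-oxoacetyl chloride F1.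
- Methanol converts F1 into methyl 2-(6-bromo-1H-indol-3-yl)-2-oxoacetate F2.
- Hydration of purchased 2-(1-methylimidazol-5-yl)acetonitrile (H2O2, K2CO3, DMSO) should give 2-(1-methylimidazol-5-yl)acetamide F3.
- F2 and F3 with KOtBu in THF (0 °C to rt) and an acidic quench should undergo condensation, imide closure and dehydration in one flask to give 14.

Step 5. Addition of the imidazolyl Grignard reagent to the crowded carbonyl may be sluggish. Warming would then allow electrocyclic opening of the cyclobutene alkoxide and drift of the metal from C5 to C2 of the imidazole. The fallback replaces the exchange-derived magnesium reagent by a harder lithium nucleophile, made by C–H lithiation of a C2-blocked imidazole, which can add at −78 °C and be quenched cold. It sets out from 7 and comes back at 11.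
- Purchased 1-methylimidazole is deprotonated with nBuLi (THF, −78 °C) to 2-lithio-1-methylimidazole F4.
- Et3SiCl converts F4 into 1-methyl-2-(triethylsilyl)imidazole F5.
- A second portion of nBuLi, in slight deficiency, gives 5-lithio-1-methyl-2-(triethylsilyl)imidazole F6.
- Addition of 7 at −78 °C should give 4-(6-bromo-1-tosylindol-3-yl)-2,3-diisopropoxy-1-[1-methyl-2-(triethylsilyl)imidazol-5-yl]-4-(trimethylsilyloxy)cyclobut-2-en-1-ol F7.
- The aqueous HCl treatment of step 5 then removes the C2 silyl group by protodesilylation and unravels the ring to 11.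

Step 3. Addition of the electron-poor indolyl Grignard reagent to the squarate may be slow. The warming then needed invites a second addition to the remaining carbonyl of the adduct. The fallback reverses the order of the two C–C bond formations. The indolyl reagent then meets a substrate with a single carbonyl and can be used in excess and warmer. It sets out from 4 and 9 (made from 8 as in step 5) and comes back at 11.
- 9 is added to 4 (THF, −78 to −40 °C) to give 4-hydroxy-2,3-diisopropoxy-4-(1-methylimidazol-5-yl)cyclobut-2-en-1-one F8.
- N-(trimethylsilyl)imidazole converts F8 into 2,3-diisopropoxy-4-(1-methylimidazol-5-yl)-4-(trimethylsilyloxy)cyclobut-2-en-1-one F9.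
- 5 (from 3, in excess, −20 to 0 °C) should add to give 1-(6-bromo-1-tosylindol-3-yl)-2,3-diisopropoxy-4-(1-methylimidazol-5-yl)-4-(trimethylsilyloxy)cyclobut-2-en-1-ol F10.
- Aqueous HCl as in step 5 leads to 11.

**Further compounds**
F1 | step 6 | 2-(6-bromo-1H-indol-3-yl)-2-oxoacetyl chloride | O=C(Cl)C(=O)c1c[nH]c2cc(Br)ccc12
F2 | step 6 | methyl 2-(6-bromo-1H-indol-3-yl)-2-oxoacetate | COC(=O)C(=O)c1c[nH]c2cc(Br)ccc12
F3 | step 6 | 2-(1-methylimidazol-5-yl)acetamide | Cn1cncc1CC(N)=O
F4 | step 5 | 2-lithio-1-methylimidazole | [Li]c1nccn1C
F5 | step 5 | 1-methyl-2-(triethylsilyl)imidazole | CC[Si](CC)(CC)c1nccn1C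
F6 | step 5 | 5-lithio-1-methyl-2-(triethylsilyl)imidazole | [Li]c1cnc([Si](CC)(CC)CC)n1C
F7 | step 5 | 4-(6-bromo-1-tosylindol-3-yl)-2,3-diisopropoxy-1-[1-methyl-2-(triethylsilyl)imidazol-5-yl]-4-(trimethylsilyloxy)cyclobut-2-en-1-ol | CC(C)OC1=C(OC(C)C)C(O[Si](C)(C)C)(c2cn(S(=O)(=O)c3ccc(C)cc3)c3cc(Br)ccc23)C1(O)c1cnc([Si](CC)(CC)CC)n1C
F8 | step 3 | 4-hydroxy-2,3-diisopropoxy-4-(1-methylimidazol-5-yl)cyclobut-2-en-1-one | CC(C)OC1=C(OC(C)C)C(O)(c2cncn2C)C1=O
F9 | step 3 | 2,3-diisopropoxy-4-(1-methylimidazol-5-yl)-4-(trimethylsilyloxy)cyclobut-2-en-1-one | CC(C)OC1=C(OC(C)C)C(O[Si](C)(C)C)(c2cncn2C)C1=O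
F10 | step 3 | 1-(6-bromo-1-tosylindol-3-yl)-2,3-diisopropoxy-4-(1-methylimidazol-5-yl)-4-(trimethylsilyloxy)cyclobut-2-en-1-ol | CC(C)OC1=C(OC(C)C)C(O[Si](C)(C)C)(c2cncn2C)C1(O)c1cn(S(=O)(=O)c2ccc(C)cc2)c2cc(Br)ccc12
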